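**Retrosynthetic overview**

- The butenolide is closed last by ring-closing metathesis of an allyl 2-(1-hydroxyalkyl)acrylate; its C-12 carbinol comes from a catalyst-controlled Morita–Baylis–Hillman reaction on a C-12 aldehyde.
- Rings A and B form in one cation–olefin cascade (ring A first, ring B in the same event) from an acyclic, unprotected epoxy diol: epoxide opening at C-4, chair–chair folding, allylsilane termination to the 8(17)-methylene.
- C-3 and the quaternary C-4 (axial CH2OH) come from Sharpless epoxidation of a (Z)-2-methyl allylic alcohol; the cascade relays this to C-5, C-9 and C-10.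
- The trisubstituted allylsilane and the C-11/C-12 arm come from syn-carbocupration of a terminal alkyne followed by oxirane opening.
- The acyclic chain comes from geranyl chloride by selective ozonolysis, Still–Gennari olefination, reduction and propargylation.

Assumption: the target is (12R)-14-deoxy-12-hydroxyandrographolide (an ent-labdane); labdane numbering (C-1 to C-20, C-19 = axial CH2OH, C-17 = exocyclic CH2) is used for positions, and small reagents that donate atoms are given on the reagent line and not numbered.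

**Step 1**
Reactants: 1 geranyl chloride [(2E)-1-chloro-3,7-dimethylocta-2,6-diene]
Product: 2 (4E)-6-chloro-4-methylhex-4-enal
Conditions: O3 (1.0 equiv), pyridine (3 equiv), CH2Cl2, −78 °C
Reagents that add atoms: ozone, [O-][O+]=O
Why: Chemoselective ozonolysis cleaves the electron-rich terminal alkene while the alkene next to the allylic chloride is inductively deactivated (as with geranyl acetate), pyridine breaking the carbonyl oxide down directly to the aldehyde; no stereocentre is formed and the E alkene is untouched.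

**Step 2**
Reactants: 2 (4E)-6-chloro-4-methylhex-4-enal
Product: 3 methyl (2Z,6E)-8-chloro-2,6-dimethylocta-2,6-dienoate
Conditions: phosphonate, KN(SiMe3)2, 18-crown-6, THF, −78 °C; then 2
Reagents that add atoms: methyl 2-[bis(2,2,2-trifluoroethoxy)phosphoryl]propanoate, COC(=O)C(C)P(=O)(OCC(F)(F)F)OCC(F)(F)F
Why: Still–Gennari olefination gives the (Z)-2-methyl enoate under kinetic control (typically at least 15:1), which places the future C-19 carbon cis to the chain.

**Step 3**
Reactants: 3 methyl (2Z,6E)-8-chloro-2,6-dimethylocta-2,6-dienoate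
Product: 4 (2Z,6E)-8-chloro-2,6-dimethylocta-2,6-dien-1-ol
Conditions: i-Bu2AlH (2.2 equiv), CH2Cl2, −78 °C; aq. potassium sodium tartrate
Reagents that add atoms: none
Why: 1,2-Reduction of the enoate with i-Bu2AlH at low temperature gives the allylic alcohol without touching the allylic chloride or either alkene geometry.

**Step 4**
Reactants: 4 (2Z,6E)-8-chloro-2,6-dimethylocta-2,6-dien-1-ol
Product: 5 (2Z,6E)-2,6-dimethylundeca-2,6-dien-10-yn-1-ol
Conditions: propyne, n-BuLi (2 equiv per propyne), TMEDA, Et2O/hexane, −78 → 0 °C; then 4 (pre-treated with 1 equiv n-BuLi), THF, −78 °C → rt; aq. NH4Cl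
Reagents that add atoms: propyne, CC#C
Why: SN2 propargylation of the primary allylic chloride by the sp3 carbon of 1,3-dilithiopropyne (known to alkylate geranyl halides at the α-carbon) gives the 1,5-enyne with a free terminal alkyne after protonation.

**Step 5**
Reactants: 5 (2Z,6E)-2,6-dimethylundeca-2,6-dien-10-yn-1-ol
Product: 7 (2Z,6E,10Z)-2,6-dimethyl-10-[(trimethylsilyl)methyl]trideca-2,6,10-triene-1,13-diol, via alkenylcopper 6 (not isolated)
Conditions: Me3SiCH2MgCl (3.2 equiv), CuBr·SMe2 (2.1 equiv), Et2O/Me2S, −45 → −25 °C, 48 h; then LiC≡CPr (from 1-pentyne, n-BuLi), HMPA, oxirane, −78 → −20 °C; aq. NH4Cl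
Reagents that add atoms: [(trimethylsilyl)methyl]magnesium chloride, C[Si](C)(C)C[Mg]Cl; oxirane, C1CO1
Why: Normant carbocupration adds Me3SiCH2Cu syn across the terminal alkyne (copper on the terminal carbon, cis to CH2SiMe3) and the derived mixed cuprate opens oxirane with retention, which fixes the allylsilane geometry (C-7 trans to C-11) needed for an equatorial C-9 side chain.

**Step 6**
Reactants: 7 (2Z,6E,10Z)-2,6-dimethyl-10-[(trimethylsilyl)methyl]trideca-2,6,10-triene-1,13-diol
Product: 8 [(2S,3R)-3-[(3E,7Z)-10-hydroxy-3-methyl-7-[(trimethylsilyl)methyl]deca-3,7-dien-1-yl]-2-methyloxiran-2-yl]methanol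
Conditions: Ti(OiPr)4 (20 mol%), L-(+)-diethyl tartrate (24 mol%), t-BuOOH (2 equiv), 4 Å molecular sieves, CH2Cl2, −20 °C
Reagents that add atoms: tert-butyl hydroperoxide, CC(C)(C)OO
Why: Sharpless asymmetric epoxidation oxidises only the allylic-alcohol alkene (the homoallylic allylsilane alkene is far slower), and L-(+)-tartrate gives the (2S,3R)-epoxy alcohol as with nerol, which sets C-3 (R) and the C-4 configuration that C-5 will later invert.

**Step 7**
Reactants: 8 [(2S,3R)-3-[(3E,7Z)-10-hydroxy-3-methyl-7-[(trimethylsilyl)methyl]deca-3,7-dien-1-yl]-2-methyloxiran-2-yl]methanol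
Product: 9 (1R,2R,4aS,5R,8aS)-5-(2-hydroxyethyl)-1-(hydroxymethyl)-1,4a-dimethyl-6-methylidenedecahydronaphthalen-2-ol
Conditions: MeAlCl2 (3.5 equiv), CH2Cl2, −78 → −40 °C; aq. potassium sodium tartrate
Reagents that add atoms: none
Why: In this allylsilane-terminated epoxy-polyene (cation–olefin) bicyclisation MeAlCl2 turns both hydroxyls into poorly nucleophilic aluminium alkoxides and activates the epoxide, C-5 attacks tertiary C-4 with inversion through a chair–chair transition state (C-3 oxygen equatorial, the Z-derived CH2O group axial), C-9 adds anti at C-10 to give the trans-decalin with equatorial C-9 side chain, and loss of silicon from the β-silyl cation gives only the exocyclic alkene, so C-4, C-5, C-9 and C-10 are set relative to the epoxide.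

**Step 8**
Reactants: 9 (1R,2R,4aS,5R,8aS)-5-(2-hydroxyethyl)-1-(hydroxymethyl)-1,4a-dimethyl-6-methylidenedecahydronaphthalen-2-ol
Product: 10 2-[(1R,4aS,5R,6R,8aS)-6-hydroxy-5-(hydroxymethyl)-5,8a-dimethyl-2-methylidenedecahydronaphthalen-1-yl]acetaldehyde
Conditions: TEMPO (10 mol%), PhI(OAc)2 (1.1 equiv), CH2Cl2, 0 °C → rt
Reagents that add atoms: none
Why: TEMPO/oxoammonium oxidation is selective for unhindered primary alcohols, so the C-12 carbinol reacts in preference to the secondary C-3 hydroxyl and the axial, neopentyl C-19 hydroxyl; no stereocentre is affected.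

**Step 9**
Reactants: 10 2-[(1R,4aS,5R,6R,8aS)-6-hydroxy-5-(hydroxymethyl)-5,8a-dimethyl-2-methylidenedecahydronaphthalen-1-yl]acetaldehyde
Product: 12 prop-2-en-1-yl (3R)-3-hydroxy-4-[(1R,4aS,5R,6R,8aS)-6-hydroxy-5-(hydroxymethyl)-5,8a-dimethyl-2-methylidenedecahydronaphthalen-1-yl]-2-methylidenebutanoate, via hexafluoroisopropyl ester 11 (not isolated)
Conditions: hexafluoroisopropyl acrylate (1.5 equiv), β-isocupreidine (10 mol%), DMF, −55 °C; then allyl alcohol (20 equiv), Et3N, 0 °C → rt
Reagents that add atoms: 1,1,1,3,3,3-hexafluoropropan-2-yl acrylate, C=CC(=O)OC(C(F)(F)F)C(F)(F)F; allyl alcohol, OCC=C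
Why: The Hatakeyama asymmetric Morita–Baylis–Hillman reaction sets the (R)-carbinol at C-12 under catalyst control (β-isocupreidine gives R adducts with aliphatic aldehydes), and the activated hexafluoroisopropyl ester is then transesterified by allyl alcohol.

**Step 10**
Reactants: 12 prop-2-en-1-yl (3R)-3-hydroxy-4-[(1R,4aS,5R,6R,8aS)-6-hydroxy-5-(hydroxymethyl)-5,8a-dimethyl-2-methylidenedecahydronaphthalen-1-yl]-2-methylidenebutanoate
Product: 13 3-[(1R)-1-hydroxy-2-[(1R,4aS,5R,6R,8aS)-6-hydroxy-5-(hydroxymethyl)-5,8a-dimethyl-2-methylidenedecahydronaphthalen-1-yl]ethyl]furan-2(5H)-one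
Conditions: second-generation Grubbs catalyst RuCl2(=CHPh)(PCy3)(H2IMes) (5–10 mol%), CH2Cl2 (0.005 M), 40 °C
Reagents that add atoms: none
Why: Ring-closing metathesis between the allyl ester and the acrylate methylene closes the α-substituted butenolide with loss of ethylene, the hindered exocyclic C-8 methylene being a poor metathesis partner; no stereocentre is touched.

**Compound list**

1 | geranyl chloride, (2E)-1-chloro-3,7-dimethylocta-2,6-diene | CC(C)=CCC/C(C)=C/CCl | starting material
2 | (4E)-6-chloro-4-methylhex-4-enal | O=CCC/C(C)=C/CCl | intermediate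
3 | methyl (2Z,6E)-8-chloro-2,6-dimethylocta-2,6-dienoate | COC(=O)/C(C)=C\CC/C(C)=C/CCl | intermediate
4 | (2Z,6E)-8-chloro-2,6-dimethylocta-2,6-dien-1-ol | OC/C(C)=C\CC/C(C)=C/CCl | intermediate
5 | (2Z,6E)-2,6-dimethylundeca-2,6-dien-10-yn-1-ol | OC/C(C)=C\CC/C(C)=C/CCC#C | intermediate
6 | alkenylcopper from syn addition of Me3SiCH2Cu to 5 (Cu on the former terminal alkyne carbon, cis to CH2SiMe3; C-19 oxygen as ClMg alkoxide; not isolated) | Cl[Mg]OC/C(C)=C\CC/C(C)=C/CC/C(C[Si](C)(C)C)=C/[Cu] | intermediate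
7 | (2Z,6E,10Z)-2,6-dimethyl-10-[(trimethylsilyl)methyl]trideca-2,6,10-triene-1,13-diol | OC/C(C)=C\CC/C(C)=C/CC/C(C[Si](C)(C)C)=C/CCO | intermediate
8 | [(2S,3R)-3-[(3E,7Z)-10-hydroxy-3-methyl-7-[(trimethylsilyl)methyl]deca-3,7-dien-1-yl]-2-methyloxiran-2-yl]methanol | OC[C@]1(C)O[C@@H]1CC/C(C)=C/CC/C(C[Si](C)(C)C)=C/CCO | intermediate
9 | (1R,2R,4aS,5R,8aS)-5-(2-hydroxyethyl)-1-(hydroxymethyl)-1,4a-dimethyl-6-methylidenedecahydronaphthalen-2-ol | C=C1CC[C@@H]2[C@](C)(CO)[C@H](O)CC[C@@]2(C)[C@@H]1CCO | intermediate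
10 | 2-[(1R,4aS,5R,6R,8aS)-6-hydroxy-5-(hydroxymethyl)-5,8a-dimethyl-2-methylidenedecahydronaphthalen-1-yl]acetaldehyde | C=C1CC[C@@H]2[C@](C)(CO)[C@H](O)CC[C@@]2(C)[C@@H]1CC=O | intermediate
11 | 1,1,1,3,3,3-hexafluoropropan-2-yl (3R)-3-hydroxy-4-[(1R,4aS,5R,6R,8aS)-6-hydroxy-5-(hydroxymethyl)-5,8a-dimethyl-2-methylidenedecahydronaphthalen-1-yl]-2-methylidenebutanoate (not isolated) | C=C1CC[C@@H]2[C@](C)(CO)[C@H](O)CC[C@@]2(C)[C@@H]1C[C@@H](O)C(=C)C(=O)OC(C(F)(F)F)C(F)(F)F | intermediate
12 | prop-2-en-1-yl (3R)-3-hydroxy-4-[(1R,4aS,5R,6R,8aS)-6-hydroxy-5-(hydroxymethyl)-5,8a-dimethyl-2-methylidenedecahydronaphthalen-1-yl]-2-methylidenebutanoate | C=C1CC[C@@H]2[C@](C)(CO)[C@H](O)CC[C@@]2(C)[C@@H]1C[C@@H](O)C(=C)C(=O)OCC=C | intermediate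
13 | 3-[(1R)-1-hydroxy-2-[(1R,4aS,5R,6R,8aS)-6-hydroxy-5-(hydroxymethyl)-5,8a-dimethyl-2-methylidenedecahydronaphthalen-1-yl]ethyl]furan-2(5H)-one, (12R)-14-deoxy-12-hydroxyandrographolide | C=C1CC[C@@H]2[C@](C)(CO)[C@H](O)CC[C@@]2(C)[C@@H]1C[C@@H](O)C1=CCOC1=O | target

**Step count**

Total step count: 10. Longest linear sequence: 10 steps (1 to 13); the route has no branch.

**Steps most likely to fail, with fallbacks**

Step 7 (the cascade on the unprotected epoxy diol). The free C-19 oxygen sits next to the epoxide and, once axial, lies 1,3-diaxial to the developing C-10 cation, so ether formation, semipinacol rearrangement or capture of the C-8 cation by O-12 could compete. The fallback gives up the protecting-group-free cascade. It sets out from 8: silylation of both primary hydroxyls (TBSCl, imidazole, DMF) gives the bis(tert-butyldimethylsilyl) ether of 8 F4; the same MeAlCl2 cyclisation, now on a substrate without free oxygen nucleophiles, gives the 12,19-bis(tert-butyldimethylsilyl) ether of 9 F5; Bu4NF in THF removes both silyl groups, and the sequence comes back to the route at 9.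

Step 5 (carbocupration with the sluggish Me3SiCH2 group on a substrate carrying a free alkoxide, followed by oxirane opening). The fallback builds the allylsilane by trans-hydrosilylation and cross-coupling instead. It sets out from 5: deprotonation (n-BuLi, 2.1 equiv) and opening of oxirane with BF3·OEt2 gives (2Z,6E)-2,6-dimethyltrideca-2,6-dien-10-yne-1,13-diol F1. Silylation of both hydroxyls with 1,1,3,3-tetramethyldisilazane and intramolecular endo trans-hydrosilylation with [Cp*Ru(MeCN)3]PF6 gives the six-membered alkenyl siloxane 2,2-dimethyl-3-[(3E,7Z)-9-[(dimethylsilyl)oxy]-4,8-dimethylnona-3,7-dien-1-yl]-5,6-dihydro-2H-1,2-oxasiline F2, with silicon on C-8 cis to C-11. Iododesilylation with N-iodosuccinimide (retention) gives (2Z,6E,10Z)-10-iodo-2,6-dimethyltrideca-2,6,10-triene-1,13-diol F3. Kumada coupling with Me3SiCH2MgCl and catalytic Pd(PPh3)4 then comes back to the route at 7.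

Step 8 (oxidising one of two primary alcohols in an unprotected triol). If the C-19 carbinol is oxidised competitively, the fallback replaces chemoselectivity by a protecting-group detour. It sets out from 9: 2,2-dimethoxypropane with pyridinium p-toluenesulfonate (then brief methanolysis of the mixed ketal at O-12) gives the 3,19-O-isopropylidene acetal of 9 F6; Dess–Martin periodinane with NaHCO3 gives the 3,19-O-isopropylidene acetal of 10 F7; AcOH/H2O/THF at room temperature removes the acetonide, and the sequence comes back to the route at 10.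

**Further compounds**

F1 | step 5 | (2Z,6E)-2,6-dimethyltrideca-2,6-dien-10-yne-1,13-diol | OC/C(C)=C\CC/C(C)=C/CCC#CCCO
F2 | step 5 | 2,2-dimethyl-3-[(3E,7Z)-9-[(dimethylsilyl)oxy]-4,8-dimethylnona-3,7-dien-1-yl]-5,6-dihydro-2H-1,2-oxasiline | C[SiH](C)OC/C(C)=C\CC/C(C)=C/CCC1=CCCO[Si]1(C)C
F3 | step 5 | (2Z,6E,10Z)-10-iodo-2,6-dimethyltrideca-2,6,10-triene-1,13-diol | OC/C(C)=C\CC/C(C)=C/CC/C(I)=C/CCO
F4 | step 7 | bis(tert-butyldimethylsilyl) ether of 8 | CC(C)(C)[Si](C)(C)OC[C@]1(C)O[C@@H]1CC/C(C)=C/CC/C(C[Si](C)(C)C)=C/CCO[Si](C)(C)C(C)(C)C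
F5 | step 7 | 12,19-bis(tert-butyldimethylsilyl) ether of 9 | C=C1CC[C@@H]2[C@](C)(CO[Si](C)(C)C(C)(C)C)[C@H](O)CC[C@@]2(C)[C@@H]1CCO[Si](C)(C)C(C)(C)C
F6 | step 8 | 3,19-O-isopropylidene acetal of 9 | C=C1CC[C@@H]2[C@]3(C)COC(C)(C)O[C@@H]3CC[C@@]2(C)[C@@H]1CCO
F7 | step 8 | 3,19-O-isopropylidene acetal of 10 | C=C1CC[C@@H]2[C@]3(C)COC(C)(C)O[C@@H]3CC[C@@]2(C)[C@@H]1CC=O
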